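## The problem

The target (35) joins a diarylheptanoid to a chalcone through an oxane whose four substituents are all equatorial (2S,3R,4R,6S): the 4-hydroxyphenyl group at C2, the side chain at C3, ring A at C4 and the phenethyl group at C6. Two further stereocentres lie outside the ring: the benzylic, allylic carbon C1′ (S) on C3, and the carbinol C5′ (S) further along an E-alkenyl chain (side chain numbered C1′ to C7′). C4 is the natural control element for the ring. Addition to a flat ring anti to ring A fixes C6, and C2 and C3 can be left to equilibration if a ketone sits on C3, because the all-equatorial arrangement is the thermodynamic one; C1′ rotates freely against the ring and C5′ is remote, so both need catalyst control. The 2′-hydroxychalcone, the E-alkene and the 4-oxybenzylic C2–O1 bond rule out hydrogenolysis and strong Lewis acids late on, so the seven phenols need a group that leaves under mild protic acid. Ring A is a 2,6-dioxygenated 4-methoxyphenyl group whose two open positions are equivalent until the cinnamoyl group is attached; a late acylation is therefore regiochemically safe, but any electrophile carrying ring A is crowded and electron-rich. The feature that opens the key step is that C3 carries two carbons, C2 and C1′, each bonded to the same 4-hydroxyphenyl group. C2–C3–C1′ is thus a masked symmetric 1,3-diaryl-1,3-dione, and C4–C5–C6 are the β-carbon, α-carbon and carbonyl carbon of an enone bearing ring A.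

## Retrosynthesis

**35 from 34.** The last cut removes seven methoxymethyl (MOM) ethers and one silyl ether from 34. MOM is preferred to benzyl (hydrogenolysis would take the two alkenes) and to methyl (ring A keeps one methoxy group); all eight groups leave together in methanolic HCl.

**34 from 29 and 32.** The aryl–carbonyl bond of the chalcone is cut, giving the ring A C–H compound 29 and the cinnamoyl N-methoxy-N-methyl amide 32. Against an aldol cut of the chalcone this saves a step on the advanced material. The forward reaction needs lithiation only at a ring A position flanked by two oxygens; either of the two gives the same product.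

**29 from 21 and 28.** The C1′–C2′ bond is cut to benzylic chloride 21 and E-vinyl bromide 28. Cutting C2′=C3′ instead would require an epimerisable α-aryl aldehyde at C1′. The nickel-catalysed reductive coupling passes through a planar benzylic radical, so 21 may be an epimer mixture, and the chiral ligand is asked to set C1′.

**21 from 20 from 19.** Chloride and alcohol are traced to the aryl ketone 19, the carbonyl that the dione leaves on C3.

**19 from 18 from 16.** The O1–C2 bond is cut in the oxa-Michael sense, giving hydroxy enone 18. 18 comes from the cyclic vinylogous ester 16 by 1,2-reduction and hydrolytic allylic transposition. Because both aryl groups are the same, the former carbonyl carbon can become the aryl-bearing ring carbon and the former enol ether carbon the ketone. This route is preferred to a direct conjugate reduction of a tetrasubstituted β-alkoxy-β-aryl enone, which has little precedent. The ring closure is asked to deliver C2 and C3 under thermodynamic control. The O1–C6 and C3–C4 bonds made in the key step stay intact throughout.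

**16 from 15.** Adding back the C5=C6 double bond gives the 4H-pyran 15, with C4 as its only stereocentre.

**15 from 5 and 12 (key step).** Cutting C3–C4 and O1–C6 gives the symmetric dione 5 and enone 12, both achiral. The forward step needs only face selectivity at C4; the symmetry of 5 removes any regiochemical question.

**12 from 7 and 11.** An aldol cut of the enone gives ketone 7 (from raspberry ketone 6) and aldehyde 11, made from 5-methoxyresorcinol 8 through 9 by directed lithiation.

**5 from 2 and 4.** A Claisen cut gives the protected acetophenone 2 and benzoate 4, from 1 and 3.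

**28 from 22.** The vinyl bromide comes from alkyne 26 by hydrozirconation. 26 is the silyl ether of alcohol 25, made by asymmetric propargylation of aldehyde 24, itself from ester 22 through 23.

**32 from 30.** The amide comes from 4-hydroxybenzaldehyde 30 through 31 by a Horner–Wadsworth–Emmons reaction.

## Roads not taken

Alternative 1: Ring A is taken apart instead of the oxane. The cut removes the two ring A bonds that flank the carbon on C4 and its silyloxy-bearing neighbour, leading to the C4 triisopropylsiloxyalkyne A2 and 3-methoxycyclobutenone A3. Heated together they would give the resorcinol monosilyl ether A1 by a Danheiser benzannulation (ring opening to a vinylketene, [2+2] addition, second opening, 6π closure).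
- Merits: ring A arrives last, so nothing is ever run beside a crowded, electron-rich aryl group. The arene regiochemistry is fixed by the mechanism, and the one free phenol of A1 could steer the cinnamoyl group to its open ortho position. On both points this is better than the chosen plan, whose key step must attack the carbon next to ring A.
- Weak points: A2 is the complete oxane with all six stereocentres, which a separate route must supply with only an ester-derived ynol ether at C4. Making the siloxyalkyne needs strong base next to β-alkoxy and benzylic positions, and the benzannulation is then run hot on the most advanced intermediate.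
- Comparison: the chosen plan has ring A in three steps from 8 and already in place when the ring and C4 are made in one catalytic step. Alternative 1 moves the stereochemical problem elsewhere without solving it.

Alternative 2: The C3–C1′ and C4–C5 bonds are cut together. 5-(Methoxymethoxy)-7-methoxycoumarin A5 is the dienophile through C3=C4 and the 1-aryl-3-silyloxybutadiene A6 the diene. The cis-fused Diels–Alder adduct A4 holds C1′, C3 and C4 as a triad, with the lactone carbonyl as the future C2 and the silyl enol ether carbon as the future C6.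
- Merits: suprafacial addition ties C1′ to C3 and C4 in one step. This is the centre the chosen plan leaves to a late catalyst-controlled coupling, and here alternative 2 is the stronger design.
- Weak points: coumarins are poor dienophiles and a 5,7-dioxygenated one is poorer still, so pressure or strong Lewis acids would be needed, with no dependable way to make the addition enantioselective; endo/exo control at C1′ is open. Afterwards the cyclohexene must be cleaved, the lactone carbon arylated, a phenethyl group added at C6 and the oxane closed and reduced at C2 and C6.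
- Comparison: against the better control of C1′ the chosen plan sets step economy in the ring: after 15, O1–C6 and C4 are in place, and C2, C3 and C6 follow in three steps.

Alternative 3: O1 is inserted late. Baeyer–Villiger oxidation of the 2-aryl-3-vinyl-4-(ring A)cyclopentanone A8 would move the aryl-bearing carbon to oxygen with retention and give lactone A7 with C2, C3 and C4 set.
- Merits: the trans,trans triad of a cyclopentanone can be corrected by epimerisation, and the 4-alkoxybenzylic carbon migrates preferentially. The lactone carbonyl is an ideal handle for C6: phenethyl addition and axial silane reduction of the lactol is a more secure way to the 2,6-cis relationship than the face-selective hydrogenation of the chosen route.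
- Weak points: a peracid meets the trioxygenated ring A and the vinyl group. The silane reduction needs a Lewis acid that MOM ethers and a 2-aryloxane tolerate poorly. C1′ in A7 is only a vinyl carbon and still has to receive its aryl group and chain with stereocontrol, a long detour. A8 itself needs an asymmetric synthesis of three contiguous centres.
- Comparison: the chosen plan builds the ring from two achiral pieces under one chiral catalyst and has C1′ attached to C3 as a carbonyl from the start.

Key step: step 8

Assumption: the senses of induction of the amine catalyst (step 8), the phosphoric acid (step 16) and the bis(oxazoline) ligand (step 19) are taken from the closest model reactions; each is available in both mirror-image or pseudoenantiomeric forms, and the form named is exchanged if the sense proves opposite.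

## Route

Step 1
Reactants: 1 4′-hydroxyacetophenone
Product: 2 4′-(methoxymethoxy)acetophenone
Conditions: MOMCl, i-Pr2NEt, CH2Cl2, 0 °C → rt
Reagents that add atoms: chloromethyl methyl ether, COCCl
Why: O-alkylation of the phenol (Williamson-type acetal formation) under amine base; the ketone is untouched.

Step 2
Reactants: 3 methyl 4-hydroxybenzoate
Product: 4 methyl 4-(methoxymethoxy)benzoate
Conditions: MOMCl, i-Pr2NEt, CH2Cl2, 0 °C → rt
Reagents that add atoms: chloromethyl methyl ether, COCCl
Why: O-alkylation of the phenol as in step 1.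

Step 3
Reactants: 2 4′-(methoxymethoxy)acetophenone; 4 methyl 4-(methoxymethoxy)benzoate
Product: 5 1,3-bis[4-(methoxymethoxy)phenyl]propane-1,3-dione
Conditions: NaH, THF, 65 °C; then AcOH
Reagents that add atoms: none
Why: Crossed Claisen condensation of the ketone enolate with a non-enolisable ester; the product is drawn off as its stabilised sodium enolate, and MOM ethers tolerate the base.

Step 4
Reactants: 6 4-(4-hydroxyphenyl)butan-2-one (raspberry ketone)
Product: 7 4-[4-(methoxymethoxy)phenyl]butan-2-one
Conditions: MOMCl, i-Pr2NEt, CH2Cl2, 0 °C → rt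
Reagents that add atoms: chloromethyl methyl ether, COCCl
Why: O-alkylation of the phenol as in step 1.

Step 5
Reactants: 8 5-methoxyresorcinol
Product: 9 1-methoxy-3,5-bis(methoxymethoxy)benzene
Conditions: MOMCl (2.5 equiv), i-Pr2NEt, CH2Cl2, 0 °C → rt
Reagents that add atoms: chloromethyl methyl ether, COCCl
Why: Double O-alkylation of the resorcinol; the MOM groups also serve as directing groups in step 6.

Step 6
Reactants: 9 1-methoxy-3,5-bis(methoxymethoxy)benzene
Product: 11 4-methoxy-2,6-bis(methoxymethoxy)benzaldehyde, via aryllithium 10 (not isolated)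
Conditions: n-BuLi, TMEDA, THF, 0 °C; then DMF, 0 °C → rt; H2O
Reagents that add atoms: N,N-dimethylformamide, CN(C)C=O
Why: Directed ortho-metalation and formylation; the position between the two MOM ethers is the most acidic and best chelated, so lithiation there outruns the two positions next to the methoxy group.

Step 7
Reactants: 7 4-[4-(methoxymethoxy)phenyl]butan-2-one; 11 4-methoxy-2,6-bis(methoxymethoxy)benzaldehyde
Product: 12 (E)-1-[4-methoxy-2,6-bis(methoxymethoxy)phenyl]-5-[4-(methoxymethoxy)phenyl]pent-1-en-3-one
Conditions: KOH, EtOH/H2O, rt → 40 °C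
Reagents that add atoms: none
Why: Claisen–Schmidt aldol condensation; under base a methyl alkyl ketone reacts with a non-enolisable aryl aldehyde at the methyl group, and dehydration gives the conjugated E-enone.

Step 8
Reactants: 5 1,3-bis[4-(methoxymethoxy)phenyl]propane-1,3-dione; 12 ring A enone
Product: 15 (4S)-3-aroyl-2-aryl-4-(ring A)-6-phenethyl-4H-pyran (aryl = 4-(methoxymethoxy)phenyl), via Michael adduct 13 (not isolated), via cyclic hemiketal 14 (not isolated)
Conditions: 5 (1.5 equiv), 9-amino-9-deoxy-epi-quinine (20 mol %), CF3CO2H (40 mol %), toluene, 40 °C; then PPTS (0.5 equiv), 4 Å MS, 60 °C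
Reagents that add atoms: none
Why: The primary amine condenses with the ketone of 12 to an iminium ion, which activates the hindered, electron-rich enone, and the enol of 5 adds through its central carbon to one face of C4, forming C3–C4; hydrolysis releases triketone 13. The closest known reaction type is the cinchona primary amine-catalysed Michael addition of 1,3-dicarbonyl compounds to β-aryl enones followed by hemiketalisation and dehydration to 4H-pyrans and 4H-chromenes. Under the pyridinium acid the dione enol oxygen of 13 attacks the C6 ketone in a 6-exo-trig closure to hemiketal 14 (O1–C6), which loses water towards C5 to give 15. The only new stereocentre, C4 (S in 15, the arrangement needed in the target), is set by the catalyst, which shields one face of the iminium ion. Only this π-facial selectivity is needed: the two aroyl groups of 5 are identical, so there is no regiochemical choice in enolisation or ring closure, and the E geometry of 12 fixes the iminium geometry. Dehydrating in the same flask removes 13 from the retro-Michael equilibrium, the main threat to conversion and to the configuration at C4; the acid is kept weak so that the MOM ethers and the 4H-pyran survive.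

Step 9
Reactants: 15 (4S)-4H-pyran
Product: 16 (4S,6S)-3-aroyl-2-aryl-4-(ring A)-6-phenethyl-5,6-dihydro-4H-pyran
Conditions: H2 (1 atm), Pd/C, EtOAc, rt
Reagents that add atoms: none
Why: Heterogeneous syn hydrogenation of the electron-rich trisubstituted enol ether; the tetrasubstituted push–pull C2=C3 and the aryl ketone react much more slowly. Ring A sits pseudoaxial on the boat-like 4H-pyran, so hydrogen arrives on the opposite face and the phenethyl group ends up cis to ring A (6S).

Step 10
Reactants: 16 (4S,6S)-dihydropyran vinylogous ester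
Product: 18 (3S,5S)-5-hydroxy-2-arylidene-1,7-diaryl-3-(ring A)heptan-1-one (hydroxy enone), via allylic alcohol 17 (not isolated)
Conditions: i-Bu2AlH, CH2Cl2, −78 °C; then 0.5 M HCl, THF/H2O, 0 °C
Reagents that add atoms: water, O
Why: 1,2-Hydride addition to the vinylogous ester carbonyl, then hydrolytic allylic transposition (Stork–Danheiser type): acid ionises the doubly benzylic allylic alcohol 17, water adds at the enol ether carbon, and the hemiketal opens to the transposed enone with C6–OH free. Because both aryl groups are the same, the old carbonyl carbon can now become the aryl-bearing ring carbon C2 and the old enol ether carbon the ketone on C3.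

Step 11
Reactants: 18 hydroxy enone
Product: 19 (2S,3S,4R,6S)-3-aroyl-2-aryl-4-(ring A)-6-phenethyloxane (all substituents equatorial)
Conditions: KOt-Bu (0.3 equiv), THF, 0 °C → rt
Reagents that add atoms: none
Why: Intramolecular oxa-Michael addition (6-endo-trig) of the C6 alkoxide to the benzylidene carbon. The β-alkoxy ketone equilibrates by retro-oxa-Michael addition and enolisation, so C2 and C3 settle in the all-equatorial isomer under control of C4 and C6.

Step 12
Reactants: 19 oxane ketone
Product: 20 benzylic alcohol (both C1′ epimers)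
Conditions: NaBH4, THF/MeOH, 0 °C → rt
Reagents that add atoms: none
Why: Borohydride reduction of the aryl ketone; the configuration of the carbinol does not matter because C1′ passes through a radical in step 19.

Step 13
Reactants: 20 benzylic alcohol
Product: 21 benzylic chloride (both C1′ epimers)
Conditions: 1-chloro-N,N,2-trimethylprop-1-en-1-amine, CH2Cl2, 0 °C; used crude
Reagents that add atoms: 1-chloro-N,N,2-trimethylprop-1-en-1-amine, CC(C)=C(Cl)N(C)C
Why: Deoxychlorination with an α-chloroenamine under neutral conditions; no HCl is released, so the MOM ethers survive and the ionisable chloride is not exposed to acid or chromatography.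

Step 14
Reactants: 22 methyl 3-(4-hydroxyphenyl)propanoate
Product: 23 methyl 3-[4-(methoxymethoxy)phenyl]propanoate
Conditions: MOMCl, i-Pr2NEt, CH2Cl2, 0 °C → rt
Reagents that add atoms: chloromethyl methyl ether, COCCl
Why: O-alkylation of the phenol as in step 1.

Step 15
Reactants: 23 methyl 3-[4-(methoxymethoxy)phenyl]propanoate
Product: 24 3-[4-(methoxymethoxy)phenyl]propanal
Conditions: i-Bu2AlH (1.05 equiv), CH2Cl2, −78 °C; aq. potassium sodium tartrate
Reagents that add atoms: none
Why: Partial reduction of the ester; the tetrahedral aluminium hemiacetal is stable at −78 °C and releases the aldehyde on work-up.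

Step 16
Reactants: 24 3-[4-(methoxymethoxy)phenyl]propanal
Product: 25 (3S)-1-[4-(methoxymethoxy)phenyl]hex-5-yn-3-ol
Conditions: allenylboronic acid pinacol ester, (R)-TRIP phosphoric acid (10 mol %), 4 Å MS, toluene, 0 °C
Reagents that add atoms: allenylboronic acid pinacol ester, C=C=CB1OC(C)(C)C(C)(C)O1
Why: Chiral phosphoric acid-catalysed propargylation with an allenylboronate through a closed six-membered transition state (SE2′), which gives only the homopropargylic alcohol. The catalyst sets the carbinol centre (S), to be confirmed by Mosher ester analysis.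

Step 17
Reactants: 25 (3S)-homopropargylic alcohol
Product: 26 tert-butyl({(3S)-1-[4-(methoxymethoxy)phenyl]hex-5-yn-3-yl}oxy)dimethylsilane
Conditions: TBSCl, imidazole, DMF, rt
Reagents that add atoms: tert-butyldimethylsilyl chloride, CC(C)(C)[Si](C)(C)Cl
Why: Silylation of the secondary alcohol; the silyl ether survives steps 18, 19 and 22 and leaves with the MOM groups in step 23.

Step 18
Reactants: 26 silyl ether of the alkyne
Product: 28 {[(3S,5E)-6-bromo-1-[4-(methoxymethoxy)phenyl]hex-5-en-3-yl]oxy}(tert-butyl)dimethylsilane, via alkenylzirconocene chloride 27 (not isolated)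
Conditions: Cp2Zr(H)Cl, THF, rt; then NBS, 0 °C
Reagents that add atoms: N-bromosuccinimide, O=C1CCC(=O)N1Br
Why: Hydrozirconation adds Zr–H syn with zirconium on the terminal carbon, and bromodezirconation with NBS proceeds with retention to the E-vinyl bromide.

Step 19
Reactants: 21 benzylic chloride; 28 E-vinyl bromide
Product: 29 (2S,3R,4R,6S)-oxane carrying the (1S,2E,5S)-5-silyloxy-1,7-diarylhept-2-en-1-yl chain at C3
Conditions: NiCl2(dme) (10 mol %), (3aS,3a′S,8aR,8a′R)-2,2′-(cyclopropane-1,1-diyl)bis(3a,8a-dihydro-8H-indeno[1,2-d]oxazole) (11 mol %), Mn powder (3 equiv), NaI (0.5 equiv), DMA, 0 °C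
Reagents that add atoms: none
Why: Nickel-catalysed asymmetric reductive cross-electrophile coupling of a secondary benzylic chloride with an alkenyl bromide. The bromide adds oxidatively to zerovalent nickel, the chloride gives a planar benzylic radical (both epimers of 21 converge), and reductive elimination forms C1′–C2′ with the E geometry retained, Mn closing the cycle. The chiral bis(oxazoline) ligand decides the face of radical capture and so sets C1′ (S); the ligand antipode matched with the resident C3 centre is used.

Step 20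
Reactants: 30 4-hydroxybenzaldehyde
Product: 31 4-(methoxymethoxy)benzaldehyde
Conditions: MOMCl, i-Pr2NEt, CH2Cl2, 0 °C → rt
Reagents that add atoms: chloromethyl methyl ether, COCCl
Why: O-alkylation of the phenol as in step 1.

Step 21
Reactants: 31 4-(methoxymethoxy)benzaldehyde
Product: 32 (E)-N-methoxy-3-[4-(methoxymethoxy)phenyl]-N-methylprop-2-enamide
Conditions: diethyl {2-[methoxy(methyl)amino]-2-oxoethyl}phosphonate, NaH, THF, 0 °C → rt
Reagents that add atoms: diethyl {2-[methoxy(methyl)amino]-2-oxoethyl}phosphonate, CCOP(=O)(CC(=O)N(C)OC)OCC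
Why: Horner–Wadsworth–Emmons olefination with a stabilised phosphonate anion, which gives the E-alkene.

Step 22
Reactants: 29 coupled oxane; 32 cinnamoyl N-methoxy-N-methyl amide
Product: 34 heptakis-MOM mono-TBS ether of the target, via ring A aryllithium 33 (not isolated)
Conditions: n-BuLi (1.1 equiv), THF, −20 → 0 °C; then 32, −78 → 0 °C; H2O
Reagents that add atoms: none
Why: Directed ortho-metalation at a ring A position flanked by a MOM ether and the methoxy group (the two such positions are equivalent), faster than lithiation beside a single MOM ether. Acylation with the N-methoxy-N-methyl amide stops at the ketone through the chelated tetrahedral intermediate, giving the E-enone directly.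

Step 23
Reactants: 34 protected target
Product: 35 target
Conditions: HCl (2 M in MeOH), THF, rt → 40 °C
Reagents that add atoms: none
Why: Acid-catalysed acetal exchange removes the seven MOM ethers and solvolysis removes the silyl ether. The conditions are mild enough for the chelated 2′-hydroxychalcone, and reversible ionisation at C2 can only return the all-equatorial oxane, which is the thermodynamic isomer.

## Compound list

1 | 4′-hydroxyacetophenone | CC(=O)c1ccc(O)cc1 | starting material
2 | 4′-(methoxymethoxy)acetophenone | CC(=O)c1ccc(OCOC)cc1 | intermediate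
3 | methyl 4-hydroxybenzoate | COC(=O)c1ccc(O)cc1 | starting material
4 | methyl 4-(methoxymethoxy)benzoate | COC(=O)c1ccc(OCOC)cc1 | intermediate
5 | 1,3-bis[4-(methoxymethoxy)phenyl]propane-1,3-dione | COCOc1ccc(cc1)C(=O)CC(=O)c1ccc(OCOC)cc1 | intermediate
6 | 4-(4-hydroxyphenyl)butan-2-one (raspberry ketone) | CC(=O)CCc1ccc(O)cc1 | starting material
7 | 4-[4-(methoxymethoxy)phenyl]butan-2-one | CC(=O)CCc1ccc(OCOC)cc1 | intermediate
8 | 5-methoxyresorcinol (5-methoxybenzene-1,3-diol) | COc1cc(O)cc(O)c1 | starting material
9 | 1-methoxy-3,5-bis(methoxymethoxy)benzene | COCOc1cc(OC)cc(OCOC)c1 | intermediate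
10 | [4-methoxy-2,6-bis(methoxymethoxy)phenyl]lithium | [Li]c1c(OCOC)cc(OC)cc1OCOC | intermediate (not isolated)
11 | 4-methoxy-2,6-bis(methoxymethoxy)benzaldehyde | O=Cc1c(OCOC)cc(OC)cc1OCOC | intermediate
12 | (E)-1-[4-methoxy-2,6-bis(methoxymethoxy)phenyl]-5-[4-(methoxymethoxy)phenyl]pent-1-en-3-one | COCOc1ccc(CCC(=O)/C=C/c2c(OCOC)cc(OC)cc2OCOC)cc1 | intermediate
13 | 2-{(1R)-1-[4-methoxy-2,6-bis(methoxymethoxy)phenyl]-5-[4-(methoxymethoxy)phenyl]-3-oxopentyl}-1,3-bis[4-(methoxymethoxy)phenyl]propane-1,3-dione | COCOc1ccc(CCC(=O)C[C@@H](c2c(OCOC)cc(OC)cc2OCOC)C(C(=O)c2ccc(OCOC)cc2)C(=O)c2ccc(OCOC)cc2)cc1 | intermediate (not isolated)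
14 | {(4S)-6-hydroxy-4-[4-methoxy-2,6-bis(methoxymethoxy)phenyl]-2-[4-(methoxymethoxy)phenyl]-6-{2-[4-(methoxymethoxy)phenyl]ethyl}-5,6-dihydro-4H-pyran-3-yl}[4-(methoxymethoxy)phenyl]methanone (both C6 epimers) | COCOc1ccc(CCC2(O)C[C@@H](c3c(OCOC)cc(OC)cc3OCOC)C(C(=O)c3ccc(OCOC)cc3)=C(c3ccc(OCOC)cc3)O2)cc1 | intermediate (not isolated)
15 | {(4S)-4-[4-methoxy-2,6-bis(methoxymethoxy)phenyl]-2-[4-(methoxymethoxy)phenyl]-6-{2-[4-(methoxymethoxy)phenyl]ethyl}-4H-pyran-3-yl}[4-(methoxymethoxy)phenyl]methanone | COCOc1ccc(CCC2=C[C@@H](c3c(OCOC)cc(OC)cc3OCOC)C(C(=O)c3ccc(OCOC)cc3)=C(c3ccc(OCOC)cc3)O2)cc1 | intermediate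
16 | {(4S,6S)-4-[4-methoxy-2,6-bis(methoxymethoxy)phenyl]-2-[4-(methoxymethoxy)phenyl]-6-{2-[4-(methoxymethoxy)phenyl]ethyl}-5,6-dihydro-4H-pyran-3-yl}[4-(methoxymethoxy)phenyl]methanone | COc1cc(OCOC)c([C@@H]2C[C@H](CCc3ccc(OCOC)cc3)OC(c3ccc(OCOC)cc3)=C2C(=O)c2ccc(OCOC)cc2)c(OCOC)c1 | intermediate
17 | {(4R,6S)-4-[4-methoxy-2,6-bis(methoxymethoxy)phenyl]-2-[4-(methoxymethoxy)phenyl]-6-{2-[4-(methoxymethoxy)phenyl]ethyl}-5,6-dihydro-4H-pyran-3-yl}[4-(methoxymethoxy)phenyl]methanol (both carbinol epimers) | COc1cc(OCOC)c([C@@H]2C[C@H](CCc3ccc(OCOC)cc3)OC(c3ccc(OCOC)cc3)=C2C(O)c2ccc(OCOC)cc2)c(OCOC)c1 | intermediate (not isolated)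
18 | (3S,5S)-5-hydroxy-3-[4-methoxy-2,6-bis(methoxymethoxy)phenyl]-2-[4-(methoxymethoxy)benzylidene]-1,7-bis[4-(methoxymethoxy)phenyl]heptan-1-one (E/Z mixture, in equilibrium with its cyclic hemiketal) | COc1cc(OCOC)c([C@H](C[C@H](CCc2ccc(OCOC)cc2)O)C(=Cc2ccc(OCOC)cc2)C(=O)c2ccc(OCOC)cc2)c(OCOC)c1 | intermediate
19 | {(2S,3S,4R,6S)-4-[4-methoxy-2,6-bis(methoxymethoxy)phenyl]-2-[4-(methoxymethoxy)phenyl]-6-{2-[4-(methoxymethoxy)phenyl]ethyl}oxan-3-yl}[4-(methoxymethoxy)phenyl]methanone (all-equatorial) | COc1cc(OCOC)c([C@@H]2C[C@H](CCc3ccc(OCOC)cc3)O[C@H](c3ccc(OCOC)cc3)[C@H]2C(=O)c2ccc(OCOC)cc2)c(OCOC)c1 | intermediate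
20 | {(2S,3R,4R,6S)-4-[4-methoxy-2,6-bis(methoxymethoxy)phenyl]-2-[4-(methoxymethoxy)phenyl]-6-{2-[4-(methoxymethoxy)phenyl]ethyl}oxan-3-yl}[4-(methoxymethoxy)phenyl]methanol (both carbinol epimers) | COc1cc(OCOC)c([C@@H]2C[C@H](CCc3ccc(OCOC)cc3)O[C@H](c3ccc(OCOC)cc3)[C@H]2C(O)c2ccc(OCOC)cc2)c(OCOC)c1 | intermediate
21 | (2S,3S,4R,6S)-3-{chloro[4-(methoxymethoxy)phenyl]methyl}-4-[4-methoxy-2,6-bis(methoxymethoxy)phenyl]-2-[4-(methoxymethoxy)phenyl]-6-{2-[4-(methoxymethoxy)phenyl]ethyl}oxane (both epimers at the chloride carbon) | COc1cc(OCOC)c([C@@H]2C[C@H](CCc3ccc(OCOC)cc3)O[C@H](c3ccc(OCOC)cc3)[C@H]2C(Cl)c2ccc(OCOC)cc2)c(OCOC)c1 | intermediate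
22 | methyl 3-(4-hydroxyphenyl)propanoate | COC(=O)CCc1ccc(O)cc1 | starting material
23 | methyl 3-[4-(methoxymethoxy)phenyl]propanoate | COC(=O)CCc1ccc(OCOC)cc1 | intermediate
24 | 3-[4-(methoxymethoxy)phenyl]propanal | O=CCCc1ccc(OCOC)cc1 | intermediate
25 | (3S)-1-[4-(methoxymethoxy)phenyl]hex-5-yn-3-ol | C#CC[C@@H](O)CCc1ccc(OCOC)cc1 | intermediate
26 | tert-butyl({(3S)-1-[4-(methoxymethoxy)phenyl]hex-5-yn-3-yl}oxy)dimethylsilane | C#CC[C@@H](O[Si](C)(C)C(C)(C)C)CCc1ccc(OCOC)cc1 | intermediate
27 | chlorobis(cyclopentadienyl){(1E,4S)-4-[(tert-butyldimethylsilyl)oxy]-6-[4-(methoxymethoxy)phenyl]hex-1-en-1-yl}zirconium | Cl[Zr](/C=C/C[C@@H](O[Si](C)(C)C(C)(C)C)CCc1ccc(OCOC)cc1)(C1C=CC=C1)C1C=CC=C1 | intermediate (not isolated)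
28 | {[(3S,5E)-6-bromo-1-[4-(methoxymethoxy)phenyl]hex-5-en-3-yl]oxy}(tert-butyl)dimethylsilane | Br/C=C/C[C@@H](O[Si](C)(C)C(C)(C)C)CCc1ccc(OCOC)cc1 | intermediate
29 | (2S,3R,4R,6S)-3-{(1S,2E,5S)-5-[(tert-butyldimethylsilyl)oxy]-1,7-bis[4-(methoxymethoxy)phenyl]hept-2-en-1-yl}-4-[4-methoxy-2,6-bis(methoxymethoxy)phenyl]-2-[4-(methoxymethoxy)phenyl]-6-{2-[4-(methoxymethoxy)phenyl]ethyl}oxane | COc1cc(OCOC)c([C@@H]2C[C@H](CCc3ccc(OCOC)cc3)O[C@H](c3ccc(OCOC)cc3)[C@H]2[C@H](/C=C/C[C@@H](O[Si](C)(C)C(C)(C)C)CCc2ccc(OCOC)cc2)c2ccc(OCOC)cc2)c(OCOC)c1 | intermediate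
30 | 4-hydroxybenzaldehyde | O=Cc1ccc(O)cc1 | starting material
31 | 4-(methoxymethoxy)benzaldehyde | O=Cc1ccc(OCOC)cc1 | intermediate
32 | (E)-N-methoxy-3-[4-(methoxymethoxy)phenyl]-N-methylprop-2-enamide | CON(C)C(=O)/C=C/c1ccc(OCOC)cc1 | intermediate
33 | ring A aryllithium of 29 (lithium on the ring A carbon between the methoxy group and one methoxymethoxy group) | COc1cc(OCOC)c([C@@H]2C[C@H](CCc3ccc(OCOC)cc3)O[C@H](c3ccc(OCOC)cc3)[C@H]2[C@H](/C=C/C[C@@H](O[Si](C)(C)C(C)(C)C)CCc2ccc(OCOC)cc2)c2ccc(OCOC)cc2)c(OCOC)c1[Li] | intermediate (not isolated)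
34 | (E)-1-{3-[(2S,3R,4R,6S)-3-{(1S,2E,5S)-5-[(tert-butyldimethylsilyl)oxy]-1,7-bis[4-(methoxymethoxy)phenyl]hept-2-en-1-yl}-2-[4-(methoxymethoxy)phenyl]-6-{2-[4-(methoxymethoxy)phenyl]ethyl}oxan-4-yl]-6-methoxy-2,4-bis(methoxymethoxy)phenyl}-3-[4-(methoxymethoxy)phenyl]prop-2-en-1-one | COc1cc(OCOC)c([C@@H]2C[C@H](CCc3ccc(OCOC)cc3)O[C@H](c3ccc(OCOC)cc3)[C@H]2[C@H](/C=C/C[C@@H](O[Si](C)(C)C(C)(C)C)CCc2ccc(OCOC)cc2)c2ccc(OCOC)cc2)c(OCOC)c1C(=O)/C=C/c1ccc(OCOC)cc1 | intermediate
35 | (E)-1-{3-[(2S,3R,4R,6S)-3-[(1S,2E,5S)-5-hydroxy-1,7-bis(4-hydroxyphenyl)hept-2-en-1-yl]-2-(4-hydroxyphenyl)-6-[2-(4-hydroxyphenyl)ethyl]oxan-4-yl]-2,4-dihydroxy-6-methoxyphenyl}-3-(4-hydroxyphenyl)prop-2-en-1-one | COc1cc(O)c([C@@H]2C[C@H](CCc3ccc(O)cc3)O[C@H](c3ccc(O)cc3)[C@H]2[C@H](/C=C/C[C@@H](O)CCc2ccc(O)cc2)c2ccc(O)cc2)c(O)c1C(=O)/C=C/c1ccc(O)cc1 | target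

## Step count and risks

Total step count: 23. Longest linear sequence: 12 steps (8 → 9 → 11 → 12 → 15 → 16 → 18 → 19 → 20 → 21 → 29 → 34 → 35; steps 5–13, 19, 22, 23).

Least certain steps:

**Step 8 (key step).** The conjugate addition may be slow or reversible, because the β-carbon is flanked by two ortho-alkoxy groups and ring A donates into the iminium ion; the primary amine may also be withdrawn by condensation with the dione. Either would show as low conversion and erosion of configuration at C4. The fallback reverses the polarity of bond formation at C4. It sets out from 5, 7 and 11. Knoevenagel condensation of 5 with 11 (piperidine, AcOH, toluene, reflux) gives the arylidene diketone F1, a doubly activated acceptor. Ketone 7 is converted (LDA, Me3SiCl, THF, −78 °C) into its kinetic silyl enol ether F2. Mukaiyama–Michael addition of F2 to F1 under Cu(OTf)2 and a tert-butyl bis(oxazoline) ligand, which chelates the two carbonyl groups, forms C4–C5. Desilylating work-up gives triketone 13, where the route is rejoined (acid stage of step 8 to 15).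

**Step 19.** Radical capture may be slow at the hindered, α-branched benzylic centre. The labile chloride may be lost by elimination towards C3 or by ionisation. Ligand and substrate may be mismatched, giving poor selectivity at C1′. The fallback sets C1′ by substrate-controlled hydroboration and attaches the chain by metathesis. It sets out from ketone 19. Wittig methylenation (Ph3P=CH2, THF) gives the 1,1-disubstituted alkene F4. Hydroboration with 9-BBN and oxidation (NaOH, H2O2) gives the primary alcohol F5; C1′ is set by attack on the alkene face turned away from the ring in the conformer of least allylic strain. Dess–Martin oxidation gives aldehyde F6 and a second methylenation the terminal alkene F7. Aldehyde 24 is converted by asymmetric allylboration (B-allyldiisopinocampheylborane) into the homoallylic alcohol F8 and silylated (TBSCl, imidazole) to its silyl ether F9. Cross-metathesis of F7 with F9 (second-generation Hoveyda–Grubbs catalyst, CH2Cl2, 40 °C) gives 29, where the route is rejoined.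

**Step 10 (with step 11).** In the acidic stage the allylic cation may be captured by a ring A oxygen instead of water, or the MOM ethers may begin to hydrolyse. In step 11 ring closure may stop at a mixture of C3 epimers if the equatorial preference of the aroyl group between two aryl neighbours is small. The fallback keeps the ring closed. It sets out from 16. Hydrogenation under pressure (H2, Pd(OH)2/C or Rh/Al2O3, EtOAc) adds hydrogen to C2=C3 from the face opposite ring A and gives the 2,3-cis ketone F3 (aroyl group axial). KOt-Bu (catalytic, THF) then epimerises C3 alone to give 19, where the route is rejoined.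

**Step 22.** Lithiation may compete beside one of the five other MOM ethers or at the benzylic, allylic C1′–H, giving regioisomeric or doubly acylated material. The fallback fixes the site by electrophilic substitution. It sets out from 29. NBS (MeCN, −20 °C) brominates only the trioxygenated ring A and gives the aryl bromide F10. Bromine–lithium exchange (t-BuLi, THF, −78 °C) gives aryllithium 33, where the route is rejoined (acylation with 32 to 34).

Further compounds

F1 | step 8 | 2-[4-methoxy-2,6-bis(methoxymethoxy)benzylidene]-1,3-bis[4-(methoxymethoxy)phenyl]propane-1,3-dione | COCOc1ccc(cc1)C(=O)C(=Cc1c(OCOC)cc(OC)cc1OCOC)C(=O)c1ccc(OCOC)cc1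
F2 | step 8 | trimethyl({4-[4-(methoxymethoxy)phenyl]but-1-en-2-yl}oxy)silane | C=C(O[Si](C)(C)C)CCc1ccc(OCOC)cc1
F3 | step 10 | {(2S,3R,4R,6S)-4-[4-methoxy-2,6-bis(methoxymethoxy)phenyl]-2-[4-(methoxymethoxy)phenyl]-6-{2-[4-(methoxymethoxy)phenyl]ethyl}oxan-3-yl}[4-(methoxymethoxy)phenyl]methanone (C3 epimer of 19, aroyl axial) | COc1cc(OCOC)c([C@@H]2C[C@H](CCc3ccc(OCOC)cc3)O[C@H](c3ccc(OCOC)cc3)[C@@H]2C(=O)c2ccc(OCOC)cc2)c(OCOC)c1
F4 | step 19 | (2S,3R,4R,6S)-4-[4-methoxy-2,6-bis(methoxymethoxy)phenyl]-2-[4-(methoxymethoxy)phenyl]-6-{2-[4-(methoxymethoxy)phenyl]ethyl}-3-{1-[4-(methoxymethoxy)phenyl]ethenyl}oxane | COc1cc(OCOC)c([C@@H]2C[C@H](CCc3ccc(OCOC)cc3)O[C@H](c3ccc(OCOC)cc3)[C@H]2C(=C)c2ccc(OCOC)cc2)c(OCOC)c1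
F5 | step 19 | (2S)-2-{(2S,3R,4R,6S)-4-[4-methoxy-2,6-bis(methoxymethoxy)phenyl]-2-[4-(methoxymethoxy)phenyl]-6-{2-[4-(methoxymethoxy)phenyl]ethyl}oxan-3-yl}-2-[4-(methoxymethoxy)phenyl]ethan-1-ol | COc1cc(OCOC)c([C@@H]2C[C@H](CCc3ccc(OCOC)cc3)O[C@H](c3ccc(OCOC)cc3)[C@H]2[C@H](CO)c2ccc(OCOC)cc2)c(OCOC)c1
F6 | step 19 | (2S)-2-{(2S,3R,4R,6S)-4-[4-methoxy-2,6-bis(methoxymethoxy)phenyl]-2-[4-(methoxymethoxy)phenyl]-6-{2-[4-(methoxymethoxy)phenyl]ethyl}oxan-3-yl}-2-[4-(methoxymethoxy)phenyl]acetaldehyde | COc1cc(OCOC)c([C@@H]2C[C@H](CCc3ccc(OCOC)cc3)O[C@H](c3ccc(OCOC)cc3)[C@H]2[C@H](C=O)c2ccc(OCOC)cc2)c(OCOC)c1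
F7 | step 19 | (2S,3R,4R,6S)-4-[4-methoxy-2,6-bis(methoxymethoxy)phenyl]-2-[4-(methoxymethoxy)phenyl]-6-{2-[4-(methoxymethoxy)phenyl]ethyl}-3-{(1S)-1-[4-(methoxymethoxy)phenyl]prop-2-en-1-yl}oxane | COc1cc(OCOC)c([C@@H]2C[C@H](CCc3ccc(OCOC)cc3)O[C@H](c3ccc(OCOC)cc3)[C@H]2[C@H](C=C)c2ccc(OCOC)cc2)c(OCOC)c1
F8 | step 19 | (3S)-1-[4-(methoxymethoxy)phenyl]hex-5-en-3-ol | C=CC[C@@H](O)CCc1ccc(OCOC)cc1
F9 | step 19 | tert-butyl({(3S)-1-[4-(methoxymethoxy)phenyl]hex-5-en-3-yl}oxy)dimethylsilane | C=CC[C@@H](O[Si](C)(C)C(C)(C)C)CCc1ccc(OCOC)cc1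
F10 | step 22 | ring A monobromide of 29 (bromine on the ring A carbon between the methoxy group and one methoxymethoxy group) | COc1cc(OCOC)c([C@@H]2C[C@H](CCc3ccc(OCOC)cc3)O[C@H](c3ccc(OCOC)cc3)[C@H]2[C@H](/C=C/C[C@@H](O[Si](C)(C)C(C)(C)C)CCc2ccc(OCOC)cc2)c2ccc(OCOC)cc2)c(OCOC)c1Br
A1 | alternative 1 | oxane carrying ring A as a hydroxy, triisopropylsilyloxy, methoxy arene (benzannulation product) | COc1cc(O)c([C@@H]2C[C@H](CCc3ccc(OCOC)cc3)O[C@H](c3ccc(OCOC)cc3)[C@H]2[C@H](/C=C/C[C@@H](O[Si](C)(C)C(C)(C)C)CCc2ccc(OCOC)cc2)c2ccc(OCOC)cc2)c(O[Si](C(C)C)(C(C)C)C(C)C)c1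
A2 | alternative 1 | oxane carrying a (triisopropylsilyloxy)ethynyl group at C4 | CC(C)[Si](OC#C[C@@H]2C[C@H](CCc3ccc(OCOC)cc3)O[C@H](c3ccc(OCOC)cc3)[C@H]2[C@H](/C=C/C[C@@H](O[Si](C)(C)C(C)(C)C)CCc2ccc(OCOC)cc2)c2ccc(OCOC)cc2)(C(C)C)C(C)C
A3 | alternative 1 | 3-methoxycyclobut-2-en-1-one | COC1=CC(=O)C1
A4 | alternative 2 | cis-fused tricyclic lactone with the C1′, C3, C4 triad (Diels–Alder adduct) | O=C1Oc2cc(OC)cc(OCOC)c2[C@@H]2CC(O[Si](C)(C)C(C)(C)C)=C[C@H](c3ccc(OCOC)cc3)[C@H]12
A5 | alternative 2 | 7-methoxy-5-(methoxymethoxy)coumarin | O=c1ccc2c(OCOC)cc(OC)cc2o1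
A6 | alternative 2 | (E)-tert-butyl({4-[4-(methoxymethoxy)phenyl]buta-1,3-dien-2-yl}oxy)dimethylsilane | C=C(O[Si](C)(C)C(C)(C)C)/C=C/c1ccc(OCOC)cc1
A7 | alternative 3 | oxan-2-one (lactone) with aryl, vinyl and ring A on three contiguous carbons, carbonyl at C6 | O=C1C[C@@H](c2c(OCOC)cc(OC)cc2OCOC)[C@H](C=C)[C@@H](c2ccc(OCOC)cc2)O1
A8 | alternative 3 | 2-aryl-3-vinyl-4-(ring A)cyclopentanone | O=C1C[C@@H](c2c(OCOC)cc(OC)cc2OCOC)[C@H](C=C)[C@H]1c1ccc(OCOC)cc1
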